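**Plan**

1. Numbering (ent-kaurane): ring A = C1–C5 and C10 (C19 methyl and C18 on C4, C6 on C5); lactone = C10–C20–O–C7(=O)–C8–C9; ring C = C8, C9, C11–C14; ring D = C8, C14, C13, C16, C15; C17 = exocyclic CH2.
2. Cuts: C15 oxidation level and silyl groups last; C8–C15 (ring D) back to a lactone enolate and a C13 isopropenyl group; then C9–C11 and C13–C14 together (a [3+3] opening of ring C) to a spiro-lactone allylic bromide (ring A + lactone) and 4-oxopentanal; C9–C10 to a ring A epoxide-derived radical and an acrylate; ring A (C3–C4, C5–C10) by Diels–Alder.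
3. Enabling feature: C7=O on C8 makes the triad C9–C8–C14 of the lactone ring a 2-carbonyl-allyl unit. It is nucleophilic at C9 as the allylindium and, once the double bond has moved to C8=C14, electrophilic at C14. C11 is a carbinol (former aldehyde) carbon, and C13 is alpha to C16, which is kept as a ketone until it becomes the methylidene-bearing carbon.
4. Forward order: ring A, then the spiro delta-lactone at C10, then ring C in one pot, then ring D, then the enone and deprotection.
5. Stereochemistry: C4 and C5 from the E dienophile (relative) and the chiral amine catalyst (absolute); C10 by radical addition trans to the C5 substituent; C9 by the lactone face remote from C6; C11 by a chair allylation transition state; C13 by equilibration of the acetyl group; C8 by the bridging geometry of ring D closure.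

Key step: step 10

Remark: C10 of 3–5 is drawn as the expected endo (cis to C6) epimer. This centre, the spiro carbon of 8, C8 of 12, 13, 18 and 19, and C15 of 22 are of no consequence because they become sp2 or are oxidised later.

**Route**

Step 1
Reactants: 1 ethyl (2E)-2-methyl-4-oxobut-2-enoate; 2 (1E)-buta-1,3-dien-1-yl acetate
Product: 3 ethyl (1S,5S,6R)-5-acetoxy-6-formyl-1-methylcyclohex-3-ene-1-carboxylate
Conditions: (5S)-5-benzyl-2,2,3-trimethylimidazolidin-4-one hydrochloride (20 mol %), MeCN/H2O 95:5, 0 to 23 °C
Reagents that add atoms: none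
Why: Iminium-catalysed Diels–Alder reaction in which the CH2 terminus of the diene should bond to the doubly substituted beta-carbon (C4) and the acetoxy-bearing terminus to the alpha-carbon (C5), the E geometry of 1 fixing the formyl group (C6) trans to the ester (C18) and cis to the methyl (C19), while the benzyl group of the catalyst should screen one face so that the diene adds to the Si face at C4 and C5 (absolute control).

Step 2
Reactants: 3 ethyl (1S,5S,6R)-5-acetoxy-6-formyl-1-methylcyclohex-3-ene-1-carboxylate
Product: 4 (1S,5S,6S)-5,6-bis(hydroxymethyl)-5-methylcyclohex-2-en-1-ol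
Conditions: LiAlH4, THF, 0 °C; then H2O, aq NaOH
Reagents that add atoms: none
Why: Hydride reduction with LiAlH4 converts aldehyde, ester and acetate into the triol in one operation without touching a stereocentre.

Step 3
Reactants: 4 (1S,5S,6S)-5,6-bis(hydroxymethyl)-5-methylcyclohex-2-en-1-ol
Product: 5 (1S,5S,6S)-5,6-bis(tert-butyldimethylsilyloxymethyl)-5-methylcyclohex-2-en-1-ol
Conditions: TBSCl (2.2 equiv), imidazole, DMF, 0 °C
Reagents that add atoms: tert-butyl(chloro)dimethylsilane CC(C)(C)[Si](C)(C)Cl
Why: Silylation with TBSCl and imidazole should take the two primary hydroxyls and leave the hindered secondary allylic hydroxyl free.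

Step 4
Reactants: 5 (1S,5S,6S)-5,6-bis(tert-butyldimethylsilyloxymethyl)-5-methylcyclohex-2-en-1-ol
Product: 6 (2S,3S)-2,3-bis(tert-butyldimethylsilyloxymethyl)-3-methylcyclohexan-1-one
Conditions: [Ir(cod)(PCy3)(py)]PF6 (2 mol %), THF, H2 (brief activation), then argon, 23 °C
Reagents that add atoms: none
Why: Iridium hydride-catalysed redox isomerisation of the secondary allylic alcohol (alkene migration to the enol, then tautomerisation) gives the saturated ketone under neutral conditions, so the alpha-stereocentre C5 of the beta-silyloxy ketone should neither epimerise nor eliminate.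

Step 5
Reactants: 6 (2S,3S)-2,3-bis(tert-butyldimethylsilyloxymethyl)-3-methylcyclohexan-1-one
Product: 7 (1S,2S)-1,2-bis(tert-butyldimethylsilyloxymethyl)-1-methyl-3-methylidenecyclohexane
Conditions: Zn, CH2Br2, TiCl4, THF/CH2Cl2, 0 to 23 °C
Reagents that add atoms: dibromomethane BrCBr
Why: Takai–Lombardo methylenation is a non-basic carbonyl olefination and should convert the hindered, enolisable ketone into the C10=C20 methylidene without epimerising C5.

Step 6
Reactants: 7 (1S,2S)-1,2-bis(tert-butyldimethylsilyloxymethyl)-1-methyl-3-methylidenecyclohexane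
Product: 8 4,5-bis(tert-butyldimethylsilyloxymethyl)-5-methyl-1-oxaspiro[2.5]octane (ring A as in 7; either epimer at the spiro carbon)
Conditions: mCPBA, NaHCO3, CH2Cl2, 0 °C
Reagents that add atoms: 3-chloroperoxybenzoic acid OOC(=O)c1cccc(Cl)c1
Why: Prilezhaev epoxidation of the 1,1-disubstituted alkene, in which both epimers at the spiro carbon are usable because C10 becomes a planar radical in the next step.

Step 7
Reactants: 8 4,5-bis(tert-butyldimethylsilyloxymethyl)-5-methyl-1-oxaspiro[2.5]octane; 9 2,2,2-trifluoroethyl prop-2-enoate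
Product: 11 7,8-bis(tert-butyldimethylsilyloxymethyl)-8-methyl-2-oxaspiro[5.5]undecan-3-one (C9 on C10 trans to C6 and C20 cis to C6), via trifluoroethyl hydroxy ester 10 (not isolated)
Conditions: Cp2TiCl2 (2.5 equiv), Zn dust, THF, 23 °C, slow addition of 8 and 9; aq NaH2PO4 work-up
Reagents that add atoms: none
Why: Reductive epoxide opening by Cp2TiCl (trivalent titanium, formed from Cp2TiCl2 and Zn) gives the tertiary C10 radical, which undergoes Giese addition to the acrylate on the face trans to the neighbouring C5 CH2OTBS group (this sets C10), and the resulting alkoxide lactonises onto the activated trifluoroethyl ester.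

Step 8
Reactants: 11 7,8-bis(tert-butyldimethylsilyloxymethyl)-8-methyl-2-oxaspiro[5.5]undecan-3-one
Product: 14 7,8-bis(tert-butyldimethylsilyloxymethyl)-8-methyl-4-methylidene-2-oxaspiro[5.5]undecan-3-one, via Mannich base 12 (not isolated), via trimethylammonium iodide 13 (not isolated)
Conditions: LDA (LiN(i-Pr)2), THF, −78 °C; dimethyl(methylidene)ammonium iodide, −78 to 0 °C; then MeI; then DBU, 23 °C
Reagents that add atoms: dimethyl(methylidene)ammonium iodide C=[N+](C)C.[I-]
Why: Mannich reaction of the lactone lithium enolate with the iminium salt, N-methylation and base-induced elimination of trimethylamine (alpha-methylenation) introduce C14 as the exocyclic C8=C14 alkene.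

Step 9
Reactants: 14 7,8-bis(tert-butyldimethylsilyloxymethyl)-8-methyl-4-methylidene-2-oxaspiro[5.5]undecan-3-one
Product: 15 4-(bromomethyl)-7,8-bis(tert-butyldimethylsilyloxymethyl)-8-methyl-2-oxaspiro[5.5]undec-4-en-3-one
Conditions: NBS (1.05 equiv), AIBN (cat.), PhCF3, 80 °C
Reagents that add atoms: N-bromosuccinimide BrN1C(=O)CCC1=O
Why: Wohl–Ziegler allylic bromination in which abstraction of a C9 hydrogen gives the C9–C8–C14 allyl radical, which should take bromine at the primary terminus C14 and leave the conjugated C8=C9 alkene (a C9-bromo regioisomer would give the same allylindium in step 10).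

Step 10
Reactants: 15 4-(bromomethyl)-7,8-bis(tert-butyldimethylsilyloxymethyl)-8-methyl-2-oxaspiro[5.5]undec-4-en-3-one; 16 4-oxopentanal
Product: 18 tricyclic hydroxy keto lactone (rings A + lactone + C; C11 hydroxyl cis to C10; C13 acetyl trans to C10 and to the hydroxyl; C8–H), via homoallylic indium alkoxide 17 (not isolated)
Conditions: In powder (1.5 equiv), 16 (1.5 equiv), DMF, 23 °C; then DBU (3 equiv), 23 to 40 °C, same flask
Reagents that add atoms: none
Why: Indium inserts into the allylic C–Br bond of 15, the allylindium adds through its gamma-carbon C9 to the aldehyde of 16 in a six-membered chair (Zimmerman–Traxler) transition state, forming C9–C11 and moving the double bond to C8=C14 (17), and DBU then enolises the methyl ketone towards C13 so that the enolate adds to C14 of the alpha-methylene lactone, forming C13–C14. The closest known reaction types are the Barbier-type 2-(alkoxycarbonyl)allylation of aldehydes with 2-(bromomethyl)acrylates and the base-mediated intramolecular Michael addition, here run together as a [3+3] annulation. Ring C closes in the second event by a 6-endo-trig conjugate addition. C9 should be set by approach of the aldehyde to the lactone face remote from the C5 CH2OTBS group, C11 by the chair transition state in which the ring-locked gamma-substituent C10 is trans to the CH2In carbon (anti adduct, hydroxyl cis to C10 on ring C), and C13 by thermodynamic control, since the enolisable acetyl group should settle equatorial in the chair that keeps the spiro carbon C10 equatorial and the C11 hydroxyl axial, while C8 stays epimerisable. The step needs gamma- over alpha-attack of the allylindium, reaction at the aldehyde and not the ketone, and Michael closure in preference to transfer of the lactone acyl group to the C11 oxygen; it relies for these on the usual allyl-transposing addition of 2-carbonyl-allyl indium reagents, on the low reactivity of allylindiums towards ketones, and on the covalent indium alkoxide under a non-nucleophilic amidine base.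

Step 11
Reactants: 18 tricyclic hydroxy keto lactone
Product: 19 tricyclic hydroxy lactone with a C13 isopropenyl group
Conditions: Zn, CH2Br2, TiCl4, THF/CH2Cl2, 0 to 23 °C
Reagents that add atoms: dibromomethane BrCBr
Why: Takai–Lombardo methylenation converts the C16 ketone into the isopropenyl group without base, so that C13 is not epimerised and the free C11 hydroxyl cannot attack the lactone as an alkoxide.

Step 12
Reactants: 19 tricyclic hydroxy lactone with a C13 isopropenyl group
Product: 21 tetracyclic tris-TBS ether with C8–C15 bond and C16=C17 methylidene, via bis-silyl ketene acetal 20 (not isolated)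
Conditions: TBSOTf (3 equiv), Et3N (5 equiv), CH2Cl2, 0 to 23 °C; solvent exchange; Pd(OAc)2 (1.1 equiv), DMSO, 45 °C
Reagents that add atoms: tert-butyldimethylsilyl trifluoromethanesulfonate CC(C)(C)[Si](C)(C)OS(=O)(=O)C(F)(F)F
Why: Silyl triflate/amine silylation gives the C11 silyl ether and the lactone silyl ketene acetal, which with divalent palladium undergoes oxidative cyclisation (alkene insertion of the palladium enolate, then beta-hydride elimination towards the methyl group, a Saegusa-type cycloalkenylation) to join C8 to the alkene terminus (C15) and leave the C16=C17 methylidene, C8 being set because the two-carbon bridge can only form on the face of ring C that carries the C13 substituent.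

Step 13
Reactants: 21 tetracyclic tris-TBS ether
Product: 22 15-hydroxy derivative of 21
Conditions: SeO2 (0.5 equiv), t-BuOOH, CH2Cl2, 23 °C
Reagents that add atoms: selenium dioxide O=[Se]=O (oxygen carrier); tert-butyl hydroperoxide CC(C)(C)OO (terminal oxygen source)
Why: Selenium dioxide allylic oxidation (ene reaction followed by [2,3]-sigmatropic shift) should hydroxylate C15, since the only other allylic hydrogen sits on the C13 bridgehead.

Step 14
Reactants: 22 15-hydroxy derivative of 21
Product: 23 tris-TBS ether of the target (15-oxo-16-ene)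
Conditions: Dess–Martin periodinane, NaHCO3, CH2Cl2, 23 °C
Reagents that add atoms: none
Why: Dess–Martin oxidation of the secondary allylic alcohol gives the alpha-methylene ketone under buffered conditions.

Step 15
Reactants: 23 tris-TBS ether of the target
Product: 24 target CNP0152458.1
Conditions: HF·pyridine, THF/pyridine, 0 to 23 °C
Reagents that add atoms: none
Why: Fluoride-mediated cleavage of the three silyl ethers with buffered HF·pyridine should spare the alpha-methylene ketone and the lactone.

**Compound list**

1 | ethyl (2E)-2-methyl-4-oxobut-2-enoate | CCOC(=O)/C(C)=C/C=O | starting material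
2 | (1E)-buta-1,3-dien-1-yl acetate | CC(=O)O/C=C/C=C | starting material
3 | ethyl (1S,5S,6R)-5-acetoxy-6-formyl-1-methylcyclohex-3-ene-1-carboxylate | CCOC(=O)[C@@]1(C)CC=C[C@H](OC(C)=O)[C@@H]1C=O | intermediate
4 | (1S,5S,6S)-5,6-bis(hydroxymethyl)-5-methylcyclohex-2-en-1-ol | OC[C@@]1(C)CC=C[C@H](O)[C@@H]1CO | intermediate
5 | (1S,5S,6S)-5,6-bis(tert-butyldimethylsilyloxymethyl)-5-methylcyclohex-2-en-1-ol | CC(C)(C)[Si](C)(C)OC[C@@]1(C)CC=C[C@H](O)[C@@H]1CO[Si](C)(C)C(C)(C)C | intermediate
6 | (2S,3S)-2,3-bis(tert-butyldimethylsilyloxymethyl)-3-methylcyclohexan-1-one | CC(C)(C)[Si](C)(C)OC[C@@]1(C)CCCC(=O)[C@@H]1CO[Si](C)(C)C(C)(C)C | intermediate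
7 | (1S,2S)-1,2-bis(tert-butyldimethylsilyloxymethyl)-1-methyl-3-methylidenecyclohexane | CC(C)(C)[Si](C)(C)OC[C@@]1(C)CCCC(=C)[C@@H]1CO[Si](C)(C)C(C)(C)C | intermediate
8 | 4,5-bis(tert-butyldimethylsilyloxymethyl)-5-methyl-1-oxaspiro[2.5]octane (epimers at the spiro carbon) | CC(C)(C)[Si](C)(C)OC[C@@]1(C)CCCC2(CO2)[C@@H]1CO[Si](C)(C)C(C)(C)C | intermediate
9 | 2,2,2-trifluoroethyl prop-2-enoate | C=CC(=O)OCC(F)(F)F | starting material
10 | 2,2,2-trifluoroethyl 3-[2,3-bis(tert-butyldimethylsilyloxymethyl)-1-(hydroxymethyl)-3-methylcyclohexyl]propanoate (titanium alkoxide in the flask) | OC[C@@]1(CCC(=O)OCC(F)(F)F)CCC[C@](C)(CO[Si](C)(C)C(C)(C)C)[C@H]1CO[Si](C)(C)C(C)(C)C | intermediate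
11 | 7,8-bis(tert-butyldimethylsilyloxymethyl)-8-methyl-2-oxaspiro[5.5]undecan-3-one | O=C1CC[C@]2(CO1)CCC[C@](C)(CO[Si](C)(C)C(C)(C)C)[C@H]2CO[Si](C)(C)C(C)(C)C | intermediate
12 | 4-[(dimethylamino)methyl] derivative of 11 (Mannich base) | CN(C)CC1C[C@]2(COC1=O)CCC[C@](C)(CO[Si](C)(C)C(C)(C)C)[C@H]2CO[Si](C)(C)C(C)(C)C | intermediate
13 | trimethylammonium iodide of 12 | C[N+](C)(C)CC1C[C@]2(COC1=O)CCC[C@](C)(CO[Si](C)(C)C(C)(C)C)[C@H]2CO[Si](C)(C)C(C)(C)C.[I-] | intermediate
14 | 7,8-bis(tert-butyldimethylsilyloxymethyl)-8-methyl-4-methylidene-2-oxaspiro[5.5]undecan-3-one | C=C1C[C@]2(COC1=O)CCC[C@](C)(CO[Si](C)(C)C(C)(C)C)[C@H]2CO[Si](C)(C)C(C)(C)C | intermediate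
15 | 4-(bromomethyl)-7,8-bis(tert-butyldimethylsilyloxymethyl)-8-methyl-2-oxaspiro[5.5]undec-4-en-3-one | BrCC1=C[C@]2(COC1=O)CCC[C@](C)(CO[Si](C)(C)C(C)(C)C)[C@H]2CO[Si](C)(C)C(C)(C)C | intermediate
16 | 4-oxopentanal | CC(=O)CCC=O | starting material
17 | 5-(1-hydroxy-4-oxopentyl)-4-methylidene derivative of 11 (homoallylic alcohol, indium alkoxide in the flask; C9 substituent syn to C1, hydroxyl anti to C10) | C=C1C(=O)OC[C@]2(CCC[C@](C)(CO[Si](C)(C)C(C)(C)C)[C@H]2CO[Si](C)(C)C(C)(C)C)[C@@H]1[C@H](O)CCC(C)=O | intermediate
18 | tricyclic hydroxy keto lactone (C11 hydroxyl, C13 acetyl, C8–H) | CC(=O)[C@@H]1C[C@@H](O)[C@H]2[C@@]3(CCC[C@](C)(CO[Si](C)(C)C(C)(C)C)[C@H]3CO[Si](C)(C)C(C)(C)C)COC(=O)C2C1 | intermediate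
19 | tricyclic hydroxy lactone with C13 isopropenyl group | CC(=C)[C@@H]1C[C@@H](O)[C@H]2[C@@]3(CCC[C@](C)(CO[Si](C)(C)C(C)(C)C)[C@H]3CO[Si](C)(C)C(C)(C)C)COC(=O)C2C1 | intermediate
20 | C11 TBS ether and lactone TBS ketene acetal of 19 | CC(=C)[C@@H]1C[C@@H](O[Si](C)(C)C(C)(C)C)[C@H]2[C@@]3(CCC[C@](C)(CO[Si](C)(C)C(C)(C)C)[C@H]3CO[Si](C)(C)C(C)(C)C)COC(O[Si](C)(C)C(C)(C)C)=C2C1 | intermediate
21 | tetracyclic tris-TBS ether (C15H2, C16=C17) | C=C1C[C@]23C[C@H]1C[C@@H](O[Si](C)(C)C(C)(C)C)[C@H]2[C@@]1(CCC[C@](C)(CO[Si](C)(C)C(C)(C)C)[C@H]1CO[Si](C)(C)C(C)(C)C)COC3=O | intermediate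
22 | 15-hydroxy derivative of 21 | C=C1C(O)[C@]23C[C@H]1C[C@@H](O[Si](C)(C)C(C)(C)C)[C@H]2[C@@]1(CCC[C@](C)(CO[Si](C)(C)C(C)(C)C)[C@H]1CO[Si](C)(C)C(C)(C)C)COC3=O | intermediate
23 | tris-TBS ether of the target | C=C1C(=O)[C@]23C[C@H]1C[C@@H](O[Si](C)(C)C(C)(C)C)[C@H]2[C@@]1(CCC[C@](C)(CO[Si](C)(C)C(C)(C)C)[C@H]1CO[Si](C)(C)C(C)(C)C)COC3=O | intermediate
24 | CNP0152458.1 | C=C1C(=O)[C@]23C[C@H]1C[C@@H](O)[C@H]2[C@@]1(CCC[C@](C)(CO)[C@H]1CO)COC3=O | target

**Step count**

Total steps: 15. Longest linear sequence: 15 steps (from 1 and 2 to 24; 9 and 16 are purchased).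

**Steps most likely to fail**

Step 10. The allylindium may attack through C14 instead of C9, the lactone acyl group may be transferred to the new C11 oxygen before or after ring closure, or enolisation towards C13 may be too slow. The fallback reverses the bond order and uses known reactions only. It sets out from 15. The potassium enolate of allyl 2-acetyl-4,4-dimethoxybutanoate F1 (made from allyl acetoacetate and 2-bromo-1,1-dimethoxyethane with NaH in DMF) is alkylated at C14 (K2CO3, acetone) to give the quaternary keto ester F2. Pd(PPh3)4 (zerovalent palladium) and morpholine remove the allyl ester with decarboxylation to give the keto acetal F3. Pyridinium p-toluenesulfonate in wet acetone frees the keto aldehyde F4. SmI2, LiBr and t-BuOH in THF at −78 °C then effect ketyl–olefin cyclisation of the aldehyde onto C9 of the unsaturated lactone, and brief DBU treatment equilibrates C13, which returns the route to 18.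

Step 1. The beta,beta-disubstituted iminium ion may react too slowly or with poor facial and regiochemical control, or the beta-acetoxy aldehyde may lose acetic acid. The fallback replaces asymmetric catalysis by kinetic resolution. Compounds 1 and 2 are combined thermally (toluene, 80 °C) to give 3 as the racemate, which is carried through steps 2 and 3 unchanged. After removal of any C10 epimer, Candida antarctica lipase B and vinyl acetate in MTBE should acetylate the antipode to the acetate of ent-5 F5 and leave 5 unreacted, so that the route is rejoined at 5.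

Step 9. Hydrogen abstraction may be unselective (C20–H, silyl ether CH2) or bromination may go too far. The fallback is an ionic addition–elimination. From 14, Br2 in CH2Cl2 at −78 °C gives the dibromide F6, and DBU removes HBr across C8–C9 to give 15.

**Further compounds**

F1 | step 10 | allyl 2-acetyl-4,4-dimethoxybutanoate | C=CCOC(=O)C(CC(OC)OC)C(C)=O
F2 | step 10 | allyl 2-acetyl-4,4-dimethoxy-2-[(lactone C8)methyl]butanoate (C14-alkylated keto ester) | C=CCOC(=O)C(CC(OC)OC)(C(C)=O)CC1=C[C@]2(COC1=O)CCC[C@](C)(CO[Si](C)(C)C(C)(C)C)[C@H]2CO[Si](C)(C)C(C)(C)C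
F3 | step 10 | keto acetal after deallylation and decarboxylation | CC(=O)C(CC(OC)OC)CC1=C[C@]2(COC1=O)CCC[C@](C)(CO[Si](C)(C)C(C)(C)C)[C@H]2CO[Si](C)(C)C(C)(C)C
F4 | step 10 | keto aldehyde | CC(=O)C(CC=O)CC1=C[C@]2(COC1=O)CCC[C@](C)(CO[Si](C)(C)C(C)(C)C)[C@H]2CO[Si](C)(C)C(C)(C)C
F5 | step 1 | acetate of ent-5 | CC(C)(C)[Si](C)(C)OC[C@]1(C)CC=C[C@@H](OC(C)=O)[C@H]1CO[Si](C)(C)C(C)(C)C
F6 | step 9 | 4-bromo-4-(bromomethyl) derivative of 11 | BrCC1(Br)C[C@]2(COC1=O)CCC[C@](C)(CO[Si](C)(C)C(C)(C)C)[C@H]2CO[Si](C)(C)C(C)(C)C
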